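**Retrosynthetic overview**
1. 21 ⇒ 16. The benzyl ethers are removed last. The acetate is placed on the free 8-OH of quinol 19. O8 is introduced by Elbs oxidation para to the 5-OH after O5 of flavone 16 has been unmasked, so C8 stays C–H until then.
2. 16 ⇒ 14. Ring C is closed at O1–C2 by oxidative cyclisation of a 2'-hydroxy-α-benzyloxychalcone that already holds all fifteen skeletal carbons.
3. Feature used: on ring A the bonds O1–C8a and C4–C4a stand on neighbouring carbons, and only C4a has an oxygen-bearing neighbour (C5–O). A C4a≡C8a aryne (13) is therefore polarised, and 14 ⇒ 13 + acid 12 by insertion of the aryne into the acid C–O bond.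
4. 13 ⇐ silyl triflate 8 (Si on C8a, OTf on C4a). Its pattern is fixed from bromoaldehyde 1 by chelation-controlled demethylation, benzylation, Baeyer–Villiger oxidation and retro-Brook shift. The isomer with Si on C4a would give the same aryne, but it needs a metalation that cannot tell the two ortho sites of a 3,5-dialkoxyphenol apart. 12 ⇐ aldehyde 9 + ester 10.
5. Ring order: rings A and B are bought, and ring C is the only ring made (step 8).

Key step: step 7

Assumption: 1 is taken as a catalogue compound; it is the Vilsmeier–Haack formylation product of 1-bromo-3,5-dimethoxybenzene.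

**Route**

Step 1
Reactants: 1 2-bromo-4,6-dimethoxybenzaldehyde
Product: 2 2-bromo-6-hydroxy-4-methoxybenzaldehyde
Conditions: BCl3 (1.2 equiv), CH2Cl2, −78 °C to rt; H2O
Reagents that add atoms: none
Why: Chelation-controlled Lewis-acid ether cleavage: boron binds the aldehyde oxygen and the ortho 6-methoxy oxygen in a six-membered chelate, so chloride should remove only that methyl group while the 4-methoxy group (the later 7-OMe) stays.

Step 2
Reactants: 2 2-bromo-6-hydroxy-4-methoxybenzaldehyde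
Product: 3 2-(benzyloxy)-6-bromo-4-methoxybenzaldehyde
Conditions: BnBr, K2CO3, DMF, 50 °C
Reagents that add atoms: benzyl bromide, BrCc1ccccc1
Why: Williamson etherification of the only phenol, with carbonate in DMF strong enough to break its hydrogen bond to the aldehyde.

Step 3
Reactants: 3 2-(benzyloxy)-6-bromo-4-methoxybenzaldehyde
Product: 5 2-(benzyloxy)-6-bromo-4-methoxyphenol, via aryl formate 4 (not isolated)
Conditions: mCPBA, CH2Cl2, 0 °C to rt; then K2CO3 (cat.), MeOH, rt
Reagents that add atoms: mCPBA, O=C(OO)c1cccc(Cl)c1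
Why: Baeyer–Villiger (Dakin-type) oxidation: the aryl group with ortho and para alkoxy donors migrates in preference to hydride, and mild methanolysis of formate 4 leaves the oxygen of the later triflate between bromine and benzyloxy without any regiochemical choice.

Step 4
Reactants: 5 2-(benzyloxy)-6-bromo-4-methoxyphenol
Product: 8 2-(benzyloxy)-4-methoxy-6-(trimethylsilyl)phenyl trifluoromethanesulfonate, via aryl trimethylsilyl ether 6 (not isolated), via lithium silylphenoxide 7 (not isolated)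
Conditions: (Me3Si)2NH, THF, 70 °C, then evaporate; n-BuLi, THF, −78 °C; Tf2O, −78 °C to rt
Reagents that add atoms: hexamethyldisilazane, C[Si](C)(C)N[Si](C)(C)C; triflic anhydride, O=S(=O)(OS(=O)(=O)C(F)(F)F)C(F)(F)F
Why: Standard silylaryl triflate sequence: bromine–lithium exchange outruns benzylic deprotonation at −78 °C, the aryllithium takes silicon from the neighbouring oxygen (retro-Brook 1,3-shift), and the freed phenoxide 7 is trapped by Tf2O.

Step 5
Reactants: 9 3,4-bis(benzyloxy)benzaldehyde; 10 methyl 2-(benzyloxy)acetate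
Product: 11 methyl (Z)-2-(benzyloxy)-3-[3,4-bis(benzyloxy)phenyl]prop-2-enoate
Conditions: KOt-Bu, THF, −20 °C to rt
Reagents that add atoms: none
Why: Claisen-type aldol condensation of an alkoxyacetate enolate with a non-enolisable aldehyde, in which E1cB loss of hydroxide under equilibrating conditions should put the aryl group trans to the ester (Z by the CIP rules), a geometry that has no bearing on the target.

Step 6
Reactants: 11 methyl (Z)-2-(benzyloxy)-3-[3,4-bis(benzyloxy)phenyl]prop-2-enoate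
Product: 12 (Z)-2-(benzyloxy)-3-[3,4-bis(benzyloxy)phenyl]prop-2-enoic acid
Conditions: LiOH, THF–MeOH–H2O, 40 °C; then 1 M HCl, 0 °C
Reagents that add atoms: lithium hydroxide, [Li+].[OH-]
Why: Ester saponification, to which the benzyl ethers and the conjugated enol ether are inert, with cold and brief acidification so that the enol ether is not hydrolysed.

Step 7
Reactants: 8 2-(benzyloxy)-4-methoxy-6-(trimethylsilyl)phenyl trifluoromethanesulfonate; 12 (Z)-2-(benzyloxy)-3-[3,4-bis(benzyloxy)phenyl]prop-2-enoic acid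
Product: 14 (Z)-2-(benzyloxy)-1-[2-(benzyloxy)-6-hydroxy-4-methoxyphenyl]-3-[3,4-bis(benzyloxy)phenyl]prop-2-en-1-one, via 3-benzyloxy-5-methoxybenzyne 13 (not isolated)
Conditions: CsF (4 equiv), THF, 125 °C, sealed tube
Reagents that add atoms: none
Why: Fluoride removes the silyl group of 8 and triflate leaves, which gives aryne 13, the C4a≡C8a form of ring A. The carboxylate of 12 adds to C8a, the terminus remote from the benzyloxy group, because the negative charge then builds up on C4a next to the inductively withdrawing C5–O bond; the remote 7-OMe has only a weak influence, and C8 is kept as C–H so that no second flanking oxygen cancels the bias. The aryl anion attacks its own ester carbonyl, and the four-membered alkoxide opens to the phenoxide of ketone 14, so that O1–C8a and C4–C4a are made in one operation. This is the known insertion of arynes into the C–O bond of carboxylic acids, which gives o-hydroxyaryl ketones. No ring is closed and no stereocentre is set; the Z-alkene is carried through and its geometry is lost in step 8, and any 15 formed by conjugate addition of the phenoxide is taken on together with 14. Besides regioselectivity the step needs acyl transfer to outrun protonation of the aryl anion, which hot THF should favour because CsF dissolves sparingly, releases the aryne slowly and has already turned the acid into its caesium salt.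

Step 8
Reactants: 14 (Z)-2-(benzyloxy)-1-[2-(benzyloxy)-6-hydroxy-4-methoxyphenyl]-3-[3,4-bis(benzyloxy)phenyl]prop-2-en-1-one
Product: 16 3,5-bis(benzyloxy)-2-[3,4-bis(benzyloxy)phenyl]-7-methoxy-4H-chromen-4-one, via 3-benzyloxyflavanone 15 (not isolated)
Conditions: I2 (10 mol %), DMSO, 130 °C
Reagents that add atoms: none
Why: Iodine/DMSO oxidative cyclisation of a 2'-hydroxychalcone: the phenol adds 6-endo to the benzylic β-carbon (C2) to give flavanone 15, iodination at C3 and loss of HI give the aromatic pyranone while DMSO re-oxidises HI, and the same closure of α-alkoxy-2'-hydroxychalcones to 3-alkoxyflavones is classical with SeO2.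

Step 9
Reactants: 16 3,5-bis(benzyloxy)-2-[3,4-bis(benzyloxy)phenyl]-7-methoxy-4H-chromen-4-one
Product: 17 3-(benzyloxy)-2-[3,4-bis(benzyloxy)phenyl]-5-hydroxy-7-methoxy-4H-chromen-4-one
Conditions: MgBr2·OEt2 (3 equiv), toluene–Et2O, 80 °C; then 1 M HCl
Reagents that add atoms: none
Why: Magnesium bromide cleavage of an aryl benzyl ether next to a carbonyl group: only O5 forms a six-membered chelate with the C4 carbonyl, cleavage of the 5-ether before the 3-ether is the established order for flavonol ethers, and the benzyl ethers of ring B are not activated.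

Step 10
Reactants: 17 3-(benzyloxy)-2-[3,4-bis(benzyloxy)phenyl]-5-hydroxy-7-methoxy-4H-chromen-4-one
Product: 19 3-(benzyloxy)-2-[3,4-bis(benzyloxy)phenyl]-5,8-dihydroxy-7-methoxy-4H-chromen-4-one, via potassium 8-sulfate 18 (not isolated)
Conditions: K2S2O8, KOH, H2O–pyridine, 0 °C to rt; then 2 M HCl, dioxane, 60 °C, under Ar
Reagents that add atoms: potassium persulfate, [K+].[K+].[O-]S(=O)(=O)OOS(=O)(=O)[O-]
Why: Elbs persulfate oxidation: the 5-phenoxide attacks the peroxide oxygen through its para carbon C8, a transformation established for 5-hydroxy-3,7,3',4'-tetraalkoxyflavones, and aryl sulfate 18 is then hydrolysed by acid with S–O cleavage.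

Step 11
Reactants: 19 3-(benzyloxy)-2-[3,4-bis(benzyloxy)phenyl]-5,8-dihydroxy-7-methoxy-4H-chromen-4-one
Product: 20 3-(benzyloxy)-2-[3,4-bis(benzyloxy)phenyl]-5-hydroxy-7-methoxy-4-oxo-4H-chromen-8-yl acetate
Conditions: Ac2O (1.05 equiv), pyridine, CH2Cl2, 0 °C, under Ar
Reagents that add atoms: acetic anhydride, CC(=O)OC(C)=O
Why: Selective O-acylation: the 5-OH is held in a hydrogen bond to the C4 carbonyl and is a poor nucleophile, so one equivalent of anhydride at 0 °C should acetylate only the free 8-OH.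

Step 12
Reactants: 20 3-(benzyloxy)-2-[3,4-bis(benzyloxy)phenyl]-5-hydroxy-7-methoxy-4-oxo-4H-chromen-8-yl acetate
Product: 21 gossypetin 7-methyl ether 8-acetate
Conditions: H2 (1 atm), 10% Pd/C, EtOAc–THF, rt
Reagents that add atoms: none
Why: Catalytic hydrogenolysis of the three benzyl ethers in a neutral, non-nucleophilic medium should leave the aryl acetate, the 7-OMe and the pyranone C2=C3 bond untouched, and with O7 methylated the acetyl group has no neighbouring hydroxyl to migrate to.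

**Compound list**
1 | 2-bromo-4,6-dimethoxybenzaldehyde | COc1cc(Br)c(C=O)c(OC)c1 | starting material
2 | 2-bromo-6-hydroxy-4-methoxybenzaldehyde | COc1cc(O)c(C=O)c(Br)c1 | intermediate
3 | 2-(benzyloxy)-6-bromo-4-methoxybenzaldehyde | COc1cc(Br)c(C=O)c(OCc2ccccc2)c1 | intermediate
4 | 2-(benzyloxy)-6-bromo-4-methoxyphenyl formate | COc1cc(Br)c(OC=O)c(OCc2ccccc2)c1 | intermediate
5 | 2-(benzyloxy)-6-bromo-4-methoxyphenol | COc1cc(Br)c(O)c(OCc2ccccc2)c1 | intermediate
6 | [2-(benzyloxy)-6-bromo-4-methoxyphenoxy]trimethylsilane | COc1cc(Br)c(O[Si](C)(C)C)c(OCc2ccccc2)c1 | intermediate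
7 | lithium 2-(benzyloxy)-4-methoxy-6-(trimethylsilyl)phenoxide | [Li+].COc1cc(OCc2ccccc2)c([O-])c([Si](C)(C)C)c1 | intermediate
8 | 2-(benzyloxy)-4-methoxy-6-(trimethylsilyl)phenyl trifluoromethanesulfonate | COc1cc(OCc2ccccc2)c(OS(=O)(=O)C(F)(F)F)c([Si](C)(C)C)c1 | intermediate
9 | 3,4-bis(benzyloxy)benzaldehyde | O=Cc1ccc(OCc2ccccc2)c(OCc2ccccc2)c1 | starting material
10 | methyl 2-(benzyloxy)acetate | COC(=O)COCc1ccccc1 | starting material
11 | methyl (Z)-2-(benzyloxy)-3-[3,4-bis(benzyloxy)phenyl]prop-2-enoate | COC(=O)/C(OCc1ccccc1)=C/c1ccc(OCc2ccccc2)c(OCc2ccccc2)c1 | intermediate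
12 | (Z)-2-(benzyloxy)-3-[3,4-bis(benzyloxy)phenyl]prop-2-enoic acid | OC(=O)/C(OCc1ccccc1)=C/c1ccc(OCc2ccccc2)c(OCc2ccccc2)c1 | intermediate
13 | 3-benzyloxy-5-methoxybenzyne | COC1=CC#CC(OCc2ccccc2)=C1 | intermediate
14 | (Z)-2-(benzyloxy)-1-[2-(benzyloxy)-6-hydroxy-4-methoxyphenyl]-3-[3,4-bis(benzyloxy)phenyl]prop-2-en-1-one | COc1cc(O)c(C(=O)/C(OCc2ccccc2)=C/c2ccc(OCc3ccccc3)c(OCc3ccccc3)c2)c(OCc2ccccc2)c1 | intermediate
15 | 3,5-bis(benzyloxy)-2-[3,4-bis(benzyloxy)phenyl]-7-methoxychroman-4-one (racemic, cis/trans mixture) | COc1cc(OCc2ccccc2)c2C(=O)C(OCc3ccccc3)C(c3ccc(OCc4ccccc4)c(OCc4ccccc4)c3)Oc2c1 | intermediate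
16 | 3,5-bis(benzyloxy)-2-[3,4-bis(benzyloxy)phenyl]-7-methoxy-4H-chromen-4-one | COc1cc(OCc2ccccc2)c2c(=O)c(OCc3ccccc3)c(-c3ccc(OCc4ccccc4)c(OCc4ccccc4)c3)oc2c1 | intermediate
17 | 3-(benzyloxy)-2-[3,4-bis(benzyloxy)phenyl]-5-hydroxy-7-methoxy-4H-chromen-4-one | COc1cc(O)c2c(=O)c(OCc3ccccc3)c(-c3ccc(OCc4ccccc4)c(OCc4ccccc4)c3)oc2c1 | intermediate
18 | potassium 3-(benzyloxy)-2-[3,4-bis(benzyloxy)phenyl]-5-hydroxy-7-methoxy-4-oxo-4H-chromen-8-yl sulfate | COc1cc(O)c2c(=O)c(OCc3ccccc3)c(-c3ccc(OCc4ccccc4)c(OCc4ccccc4)c3)oc2c1OS(=O)(=O)[O-].[K+] | intermediate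
19 | 3-(benzyloxy)-2-[3,4-bis(benzyloxy)phenyl]-5,8-dihydroxy-7-methoxy-4H-chromen-4-one | COc1cc(O)c2c(=O)c(OCc3ccccc3)c(-c3ccc(OCc4ccccc4)c(OCc4ccccc4)c3)oc2c1O | intermediate
20 | 3-(benzyloxy)-2-[3,4-bis(benzyloxy)phenyl]-5-hydroxy-7-methoxy-4-oxo-4H-chromen-8-yl acetate | COc1cc(O)c2c(=O)c(OCc3ccccc3)c(-c3ccc(OCc4ccccc4)c(OCc4ccccc4)c3)oc2c1OC(C)=O | intermediate
21 | gossypetin 7-methyl ether 8-acetate, 2-(3,4-dihydroxyphenyl)-3,5-dihydroxy-7-methoxy-4-oxo-4H-chromen-8-yl acetate | COc1cc(O)c2c(=O)c(O)c(-c3ccc(O)c(O)c3)oc2c1OC(C)=O | target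

**Step count**
Total step count: 12.
Longest linear sequence: 10 (steps 1–4 and 7–12, from 1).

**Steps most likely to fail**

Step 7.
- What may go wrong: the aryl anion formed after carboxylate addition is flanked on both sides and may be protonated before it reaches the ester carbonyl, so that plain O-arylation takes over. Surplus aryne may also arylate the product phenoxide.
- Fallback: it sets out from 9, returns at 16 and builds ring A–C4 classically.
- Commercial 2',6'-dihydroxy-4'-methoxyacetophenone is monobenzylated (BnBr, K2CO3, acetone; the second hydroxyl stays chelated) to 1-[2-(benzyloxy)-6-hydroxy-4-methoxyphenyl]ethan-1-one F1.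
- Claisen–Schmidt condensation with 9 (KOH, EtOH) should give (E)-1-[2-(benzyloxy)-6-hydroxy-4-methoxyphenyl]-3-[3,4-bis(benzyloxy)phenyl]prop-2-en-1-one F2.
- I2/DMSO closes it to 5-(benzyloxy)-2-[3,4-bis(benzyloxy)phenyl]-7-methoxy-4H-chromen-4-one F3.
- Dimethyldioxirane epoxidises C2=C3 to 5-(benzyloxy)-2-[3,4-bis(benzyloxy)phenyl]-2,3-epoxy-7-methoxychroman-4-one F4.
- Catalytic TsOH opens F4 to 5-(benzyloxy)-2-[3,4-bis(benzyloxy)phenyl]-3-hydroxy-7-methoxy-4H-chromen-4-one F5.
- BnBr/K2CO3 then gives 16.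

Step 10.
- What may go wrong: conversion of a poorly soluble, hydrogen-bonded phenol may be low. Ring C may open in alkali. The quinol may be oxidised by air during sulfate hydrolysis.
- Fallback: it sets out from 16, returns at 19 and replaces the phenoxide–persulfate reaction by halogenation and C–B oxidation.
- NBS (DMF, 0 °C) should brominate C8, the position at which 5,7-dialkoxyflavones take up electrophilic halogen. The product is 3,5-bis(benzyloxy)-2-[3,4-bis(benzyloxy)phenyl]-8-bromo-7-methoxy-4H-chromen-4-one F6.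
- Miyaura borylation (B2pin2, PdCl2(dppf), KOAc, dioxane, 90 °C) gives 3,5-bis(benzyloxy)-2-[3,4-bis(benzyloxy)phenyl]-7-methoxy-8-(4,4,5,5-tetramethyl-1,3,2-dioxaborolan-2-yl)-4H-chromen-4-one F7.
- NaBO3·4H2O (THF–H2O) gives 3,5-bis(benzyloxy)-2-[3,4-bis(benzyloxy)phenyl]-8-hydroxy-7-methoxy-4H-chromen-4-one F8.
- MgBr2·OEt2, used as in step 9, frees O5 to give 19.

Step 8.
- What may go wrong: iodine may attack the enol-ether carbon and bring about 5-exo closure. Benzyl groups may be lost to HI at 130 °C. The reaction may stall at the flavanone oxidation level.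
- Fallback: it sets out from 8, returns at 16 and brings C2 in at the carboxylic acid oxidation level, so that no oxidation is needed.
- The insertion of step 7 is run with benzyloxyacetic acid in place of 12 (CsF, THF, 125 °C) to give 2-(benzyloxy)-1-[2-(benzyloxy)-6-hydroxy-4-methoxyphenyl]ethan-1-one F9.
- Esterification with commercial 3,4-bis(benzyloxy)benzoic acid (EDC, DMAP, CH2Cl2) gives 3-(benzyloxy)-2-[(benzyloxy)acetyl]-5-methoxyphenyl 3,4-bis(benzyloxy)benzoate F10.
- Baker–Venkataraman acyl shift (KOH, pyridine, 50 °C) gives 2-(benzyloxy)-1-[2-(benzyloxy)-6-hydroxy-4-methoxyphenyl]-3-[3,4-bis(benzyloxy)phenyl]propane-1,3-dione F11.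
- Cyclodehydration (cat. TsOH, toluene, 80 °C) gives 16.

**Further compounds**
F1 | step 7 | 1-[2-(benzyloxy)-6-hydroxy-4-methoxyphenyl]ethan-1-one | CC(=O)c1c(O)cc(OC)cc1OCc1ccccc1
F2 | step 7 | (E)-1-[2-(benzyloxy)-6-hydroxy-4-methoxyphenyl]-3-[3,4-bis(benzyloxy)phenyl]prop-2-en-1-one | COc1cc(O)c(C(=O)/C=C/c2ccc(OCc3ccccc3)c(OCc3ccccc3)c2)c(OCc2ccccc2)c1
F3 | step 7 | 5-(benzyloxy)-2-[3,4-bis(benzyloxy)phenyl]-7-methoxy-4H-chromen-4-one | COc1cc(OCc2ccccc2)c2c(=O)cc(-c3ccc(OCc4ccccc4)c(OCc4ccccc4)c3)oc2c1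
F4 | step 7 | 5-(benzyloxy)-2-[3,4-bis(benzyloxy)phenyl]-2,3-epoxy-7-methoxychroman-4-one (racemic) | COc1cc(OCc2ccccc2)c2C(=O)C3OC3(c3ccc(OCc4ccccc4)c(OCc4ccccc4)c3)Oc2c1
F5 | step 7 | 5-(benzyloxy)-2-[3,4-bis(benzyloxy)phenyl]-3-hydroxy-7-methoxy-4H-chromen-4-one | COc1cc(OCc2ccccc2)c2c(=O)c(O)c(-c3ccc(OCc4ccccc4)c(OCc4ccccc4)c3)oc2c1
F6 | step 10 | 3,5-bis(benzyloxy)-2-[3,4-bis(benzyloxy)phenyl]-8-bromo-7-methoxy-4H-chromen-4-one | COc1cc(OCc2ccccc2)c2c(=O)c(OCc3ccccc3)c(-c3ccc(OCc4ccccc4)c(OCc4ccccc4)c3)oc2c1Br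
F7 | step 10 | 3,5-bis(benzyloxy)-2-[3,4-bis(benzyloxy)phenyl]-7-methoxy-8-(4,4,5,5-tetramethyl-1,3,2-dioxaborolan-2-yl)-4H-chromen-4-one | COc1cc(OCc2ccccc2)c2c(=O)c(OCc3ccccc3)c(-c3ccc(OCc4ccccc4)c(OCc4ccccc4)c3)oc2c1B1OC(C)(C)C(C)(C)O1
F8 | step 10 | 3,5-bis(benzyloxy)-2-[3,4-bis(benzyloxy)phenyl]-8-hydroxy-7-methoxy-4H-chromen-4-one | COc1cc(OCc2ccccc2)c2c(=O)c(OCc3ccccc3)c(-c3ccc(OCc4ccccc4)c(OCc4ccccc4)c3)oc2c1O
F9 | step 8 | 2-(benzyloxy)-1-[2-(benzyloxy)-6-hydroxy-4-methoxyphenyl]ethan-1-one | COc1cc(O)c(C(=O)COCc2ccccc2)c(OCc2ccccc2)c1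
F10 | step 8 | 3-(benzyloxy)-2-[(benzyloxy)acetyl]-5-methoxyphenyl 3,4-bis(benzyloxy)benzoate | COc1cc(OC(=O)c2ccc(OCc3ccccc3)c(OCc3ccccc3)c2)c(C(=O)COCc2ccccc2)c(OCc2ccccc2)c1
F11 | step 8 | 2-(benzyloxy)-1-[2-(benzyloxy)-6-hydroxy-4-methoxyphenyl]-3-[3,4-bis(benzyloxy)phenyl]propane-1,3-dione | COc1cc(O)c(C(=O)C(OCc2ccccc2)C(=O)c2ccc(OCc3ccccc3)c(OCc3ccccc3)c2)c(OCc2ccccc2)c1
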